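## Structural features

The target 20 is an isoflavan: a benzene ring (ring A) is fused through C4a and C8a to a dihydropyran (ring C, O1–C2–C3–C4), and a second benzene ring (ring B) is attached through C1' to C3. Ring A is fully differentiated: methoxyl at C5, a 3-methylbut-2-enyl (prenyl) chain at C6, free hydroxyl at C7, hydrogen at C8 and the ring oxygen at C8a. Ring B carries a methoxyl at C2' and a hydroxyl at C4'. C3 is the only stereocentre (R); it has no stereogenic neighbour to relay from, and it is a tertiary benzylic CH with no heteroatom or carbonyl on it that could guide its formation. The fragile parts are the prenyl alkene (acid, peracids, hydrogenation) and the two electron-rich phenolic rings (oxidants, electrophiles). The real difficulty is twofold: absolute control at the isolated C3, and a pentasubstituted ring A whose three different oxygen functions and prenyl group must be placed without ambiguity. The key step exploits the fact that C3 is bonded only to C1' of ring B and to two methylenes, C4 (leading to C4a) and C2 (leading to O1). C3 and C4 come from a vinylboron unit, ring B migrates onto the boron-bearing carbon C3, palladium delivers ring A to C4, and the boron left on C3 is the handle for adding C2.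

## Logic of the disconnections

20 ⇒ 19. The O1–C2 bond is cut. Ring C then opens to a primary alcohol and a phenol, and only the C8a hydroxyl can reach C2 in a six-membered closure. The forward step must activate the aliphatic hydroxyl in the presence of three phenols and must be run dilute so that the C7 and C4' hydroxyls do not react between molecules.

19 ⇒ 18. No skeletal bond is cut; the three aryl O–CH2OCH3 bonds are restored. One kind of acetal on all three phenols allows a single unmasking operation. The demand is an acid treatment mild enough to leave the prenyl group beside the freed C7 hydroxyl untouched.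

18 ⇒ 17 ⇒ 16. The C2–O bond becomes a C2–B bond, and then the C2–C3 bond is cut, so C2 is a one-carbon insertion into a C3–B bond. This reduces the acyclic stereocentre to a secondary benzylic boronate, a class that catalytic methods reach directly. The insertion must proceed with retention at C3 and must work at a hindered secondary boron.

16 ⇒ 15 + 10, and 15 ⇒ 14 + 13. The C3–C1' and C4–C4a bonds are cut together. Both aryl rings are removed in one stroke, leaving a two-carbon vinylboron unit, an aryllithium and an aryl triflate, none of which contains a stereocentre. The forward step has to set C3 by catalyst control and must make the 1,2-shift beat direct transfer from boron to palladium at a triflate flanked by two oxygen substituents.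

14 ⇒ 12 ⇒ 11. The C1'–Li bond goes back to C1'–Br and the acetal O–C bond to the free phenol. The bromine para to the hydroxyl and ortho to the methoxyl in 11 fixes the ring B pattern. The forward exchange must be faster than ortho-lithiation next to the acetal.

10 ⇒ 9 ⇒ 8. The C5 O–CH3 bond is cut, and then the C6–CH2 bond of the prenyl group is traced back to an O–C bond of a tertiary allyl ether on the neighbouring oxygen. This places the prenyl group unambiguously, because in 8 the only free ortho carbon is the future C6. The forward [3,3] shift must tolerate the triflate, which blocks the other ortho position and its oxygen.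

8 ⇒ 7 ⇒ 6 ⇒ 5. The S–O bond is cut, and the aryl C–O bond at the future C4a is traced back to an aryl C–CHO bond by oxygen insertion. The formyl group thereby marks the carbon that later bears the leaving group. The oxidant must attack the aldehyde and not the alkene, which is why the alkene is still a monosubstituted vinyl group at this stage.

5 ⇒ 4 + 2, 4 ⇒ 3, 2 ⇒ 1. The tertiary allyl O–C bond and two acetal O–C bonds are cut. This leaves a symmetrical, commercial trihydroxybenzaldehyde and a carbonate of a commercial tertiary allylic alcohol. The protection must stop at two hydroxyls, and the allylation must occur at the tertiary terminus.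

## Other disconnections considered

Alternative 1: Ring A is cut at C4a–C5 and C6–C7 (with C7–C8 re-formed), back to the ring-fused cyclobutenone A2 and the methoxyalkyne A3. The forward step would be thermal: four-electron ring opening of A2, ketene–alkyne [2+2] cycloaddition with A3, a second ring opening and six-electron closure. This would give A1 with the C7 hydroxyl free, and fluoride would then remove the silyl group.
- In its favour: the polarity of the ketene–ynol ether cycloaddition dictates the ring A pattern (methoxyl carbon to C4a, prenyl-bearing carbon next to the new hydroxyl). No hindered cross-coupling is needed, and no acetal has to be removed next to the prenyl group. On these points it is better than the chosen plan, whose step 11 exposes the prenyl group to acid.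
- Against it: the cascade creates no stereocentre, so C3 must already be present in A2. A2 is a strained bicyclic 3-alkoxycyclobutenone that would need its own multi-step asymmetric synthesis. A3 is a sensitive ynol ether.
- Comparison: on mechanism it is a robust pericyclic sequence with no catalyst to tune, which equals or betters step 9 in predictability. On structure it only moves the stereochemical problem into the precursor. On step economy it is expected to be clearly longer, whereas step 9 makes two skeletal bonds and the stereocentre from three simple pieces.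

Alternative 2: The cut is O1–C2, made together with the C3–H bond, back to the phenolic 1,1-disubstituted alkene A5. In the forward step an excited acridinium photocatalyst would oxidise the ring B alkene, the C8a hydroxyl would add to the terminal carbon (6-endo), and a chiral thiol would transfer hydrogen to C3. This would give A4, and acid would then remove two acetals.
- In its favour: ring C and the stereocentre would arise in one redox-neutral step from an achiral alkene. Only one step follows the key step, which is better than the three that follow step 9.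
- Against it: hydrogen transfer from a thiol to a planar tertiary benzylic radical is fast and loosely organised, so there is no sound basis for high enantioselectivity. A5 also offers several other sites to the oxidant: the phenol, two very electron-rich rings and the prenyl alkene.
- Comparison: on structure the two plans are equal, since both need ring A functionalised at C4a beforehand. On mechanism the chosen plan rests on a catalyst class with proven enantiofacial control, while here the stereo-determining event is the unproven element.

Alternative 3: The cuts are C3–C4 and the O1–C2 acyl bond, back to the 2-(tosylmethyl)phenol A7 and the activated arylacetic ester A8. In the forward step a carbonate base would release the ortho-quinone methide A9 from A7, and the ammonium enolate formed from A8 and a chiral isothiourea would add to it and lactonise to A6. Hydride reduction to the phenol-alcohol A10, Mitsunobu closure to A4 and acetal removal would follow.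
- In its favour: the step is metal-free and convergent. The C8a oxygen is singled out automatically, so the later ring closure of A10 involves one free phenol only. That is better than step 12 of the chosen plan, which has three. The number of steps after the key step (three) is equal.
- Against it: the quinone methide has an unsubstituted methylene terminus and is prone to self-condensation. The only stereocentre in A6 is an acidic α-aryl lactone carbon, which can epimerise under the basic conditions. The lactone carbonyl has to be removed by opening and re-closing ring C. A7 needs regiocontrolled C-functionalisation between two free ortho positions of a phenol.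
- Comparison: the C–C bond formation is mechanistically well grounded, but the configurational stability of the product is the weak point. The boronate 16 of the chosen plan cannot epimerise.

Key step: step 9

Remark on the structures: the substitution pattern of 10 was traced onto ring A. C1 with the triflate becomes C4a, the 2-methoxyl C5, the 3-prenyl C6, and the 4- and 6-acetal oxygens C7 and C8a. Boron ranks below both carbon substituents, so (1R)-16 has the spatial arrangement of (3R)-20 once boron is replaced by C2 with retention. No structure needed correction.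

Design changes: a triflate salt is added to the coupling to take up the bromide left by the bromine–lithium exchange. Homologation and oxidation are run in one flask.

Assumption: one of the two available antipodes of the MandyPhos ligand delivers (1R)-16. Which one is to be settled on a model coupling with assignment of configuration.

## Route

Step 1
Reactants: 1 2-methylbut-3-en-2-ol
Product: 2 methyl 2-methylbut-3-en-2-yl carbonate
Conditions: n-BuLi, THF, −78 °C; ClCO2Me, −78 °C to rt
Reagents that add atoms: methyl chloroformate, COC(=O)Cl
Why: O-acylation of the lithium alkoxide of a tertiary allylic alcohol with a chloroformate; deprotonation first is used because the hindered tertiary hydroxyl reacts sluggishly under amine catalysis.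

Step 2
Reactants: 3 2,4,6-trihydroxybenzaldehyde
Product: 4 2-hydroxy-4,6-bis(methoxymethoxy)benzaldehyde
Conditions: MOMCl (2.1 equiv), i-Pr2NEt, CH2Cl2, 0 °C to rt
Reagents that add atoms: chloromethyl methyl ether, COCCl
Why: Williamson-type O-alkylation to the acetals; the 4-hydroxyl and one ortho hydroxyl react, while the last ortho hydroxyl is deactivated by its hydrogen bond to the formyl oxygen, so protection should stop at two groups.

Step 3
Reactants: 4 2-hydroxy-4,6-bis(methoxymethoxy)benzaldehyde; 2 methyl 2-methylbut-3-en-2-yl carbonate
Product: 5 2,4-bis(methoxymethoxy)-6-[(2-methylbut-3-en-2-yl)oxy]benzaldehyde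
Conditions: Pd(PPh3)4 (cat.), THF, 0 °C to rt
Reagents that add atoms: none
Why: Tsuji–Trost O-allylation: zerovalent palladium ionises 2 to a 1,1-dimethyl-π-allyl complex with loss of CO2, the released methoxide deprotonates the phenol, and the phenoxide attacks the more substituted allyl terminus under kinetic control to give the tertiary ether; the reaction is stopped before equilibration to the linear ether.

Step 4
Reactants: 5 2,4-bis(methoxymethoxy)-6-[(2-methylbut-3-en-2-yl)oxy]benzaldehyde
Product: 7 2,4-bis(methoxymethoxy)-6-[(2-methylbut-3-en-2-yl)oxy]phenol, via aryl formate 6 (not isolated)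
Conditions: mCPBA, CH2Cl2, 0 °C to rt; aq. NaHCO3 wash; K2CO3 (cat.), MeOH, rt
Reagents that add atoms: 3-chloroperoxybenzoic acid, O=C(OO)c1cccc(Cl)c1
Why: Baeyer–Villiger oxidation of an electron-rich benzaldehyde (Dakin-type): the trioxygenated aryl migrates in the Criegee adduct to give 6, which methanolysis cleaves; the monosubstituted vinyl group is epoxidised far more slowly than the aldehyde is oxidised, which is why this step precedes the Claisen shift that creates a trisubstituted alkene.

Step 5
Reactants: 7 2,4-bis(methoxymethoxy)-6-[(2-methylbut-3-en-2-yl)oxy]phenol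
Product: 8 2,4-bis(methoxymethoxy)-6-[(2-methylbut-3-en-2-yl)oxy]phenyl trifluoromethanesulfonate
Conditions: Tf2O, pyridine, CH2Cl2, −78 to 0 °C
Reagents that add atoms: trifluoromethanesulfonic anhydride, O=S(=O)(OS(=O)(=O)C(F)(F)F)C(F)(F)F
Why: O-sulfonylation of the phenol through the N-triflylpyridinium salt; the triflate is the later leaving group at C4a and meanwhile blocks this oxygen and this ortho position; excess pyridine keeps the acid-sensitive tertiary allyl ether and the acetals intact.

Step 6
Reactants: 8 2,4-bis(methoxymethoxy)-6-[(2-methylbut-3-en-2-yl)oxy]phenyl trifluoromethanesulfonate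
Product: 9 2-hydroxy-4,6-bis(methoxymethoxy)-3-(3-methylbut-2-enyl)phenyl trifluoromethanesulfonate
Conditions: PhNEt2, 150 °C
Reagents that add atoms: none
Why: Aromatic Claisen rearrangement: the [3,3] shift can end productively only at the unsubstituted ortho carbon (a shift to the triflate-bearing carbon is reversible), the allyl unit is inverted so that the prenyl chain appears at the future C6, and tautomerisation restores the arene; the basic solvent suppresses ionisation of the tertiary ether and acid-induced cyclisation of the product.

Step 7
Reactants: 9 2-hydroxy-4,6-bis(methoxymethoxy)-3-(3-methylbut-2-enyl)phenyl trifluoromethanesulfonate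
Product: 10 2-methoxy-4,6-bis(methoxymethoxy)-3-(3-methylbut-2-enyl)phenyl trifluoromethanesulfonate
Conditions: MeI, K2CO3, DMF, rt
Reagents that add atoms: iodomethane, CI
Why: Williamson methylation of the phenoxide; the aryl triflate and the acetals are inert to K2CO3 and MeI at room temperature, and fast alkylation by excess MeI leaves the phenoxide little time for sulfonyl transfer.

Step 8
Reactants: 11 4-bromo-3-methoxyphenol
Product: 12 1-bromo-2-methoxy-4-(methoxymethoxy)benzene
Conditions: MOMCl, i-Pr2NEt, CH2Cl2, 0 °C to rt
Reagents that add atoms: chloromethyl methyl ether, COCCl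
Why: O-alkylation of the phenol to its methoxymethyl ether, which tolerates the organolithium, the ate complex and the homologation and is later removed together with the ring A acetals.

Step 9
Reactants: 12 1-bromo-2-methoxy-4-(methoxymethoxy)benzene; 13 4,4,5,5-tetramethyl-2-vinyl-1,3,2-dioxaborolane (vinylboronic acid pinacol ester); 10 2-methoxy-4,6-bis(methoxymethoxy)-3-(3-methylbut-2-enyl)phenyl trifluoromethanesulfonate
Product: 16 2-{(1R)-1-[2-methoxy-4-(methoxymethoxy)phenyl]-2-[2-methoxy-4,6-bis(methoxymethoxy)-3-(3-methylbut-2-enyl)phenyl]ethyl}-4,4,5,5-tetramethyl-1,3,2-dioxaborolane, via aryllithium 14 (not isolated), via vinylboron ate complex 15 (not isolated)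
Conditions: t-BuLi (2 equiv), Et2O, −78 °C; 13, −78 °C to rt; solvent switch to THF; 10, Pd(OAc)2 (cat.), MandyPhos ligand with bis(4-methoxy-3,5-dimethylphenyl)phosphino groups (cat.), NaOTf, 60 °C
Reagents that add atoms: none
Why: Bromine–lithium exchange gives 14, which adds to the empty boron orbital of 13 to form the ate complex 15. Zerovalent palladium, formed from Pd(OAc)2 and the bis(phosphine), adds oxidatively to 10; because triflate does not stay on the metal, the cationic divalent arylpalladium binds the electron-rich vinyl group of 15, and this triggers a 1,2-metallate shift in which the ring B aryl moves from boron to C3 anti to palladium while palladium bonds to C4. Reductive elimination then joins C4 to C4a and returns zerovalent palladium. The closest known reaction type is the palladium-catalysed enantioselective conjunctive cross-coupling of vinylboron ate complexes with aryl triflates; 10 belongs to that class of electrophile but carries two ortho oxygen substituents. No ring is closed. The single new stereocentre, C3, is set by the chiral bis(phosphine), which decides the face of the vinyl group that palladium takes; the anti, stereospecific migration turns this into the (1R) configuration, and a secondary pinacol boronate is configurationally stable. The step needs the metallate shift to win over direct transfer of aryl or vinyl from boron to palladium and over binding of the prenyl alkene: the chelating ligand and halide-free cationic palladium (NaOTf removes bromide as NaBr) favour alkene binding, the 2,4-dioxygenated aryl is a fast migrating group, and the neutral trisubstituted prenyl alkene is a far weaker ligand than the anionic vinylborate.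

Step 10
Reactants: 16 2-{(1R)-1-[2-methoxy-4-(methoxymethoxy)phenyl]-2-[2-methoxy-4,6-bis(methoxymethoxy)-3-(3-methylbut-2-enyl)phenyl]ethyl}-4,4,5,5-tetramethyl-1,3,2-dioxaborolane
Product: 18 (2R)-2-[2-methoxy-4-(methoxymethoxy)phenyl]-3-[2-methoxy-4,6-bis(methoxymethoxy)-3-(3-methylbut-2-enyl)phenyl]propan-1-ol, via homologated boronate 17 (not isolated)
Conditions: BrCH2Cl, n-BuLi, THF, −78 °C to rt; then aq. NaOH, H2O2, 0 °C to rt
Reagents that add atoms: bromochloromethane, ClCBr; hydrogen peroxide, OO
Why: Matteson homologation: chloromethyllithium, generated in the presence of 16, adds to boron and the benzylic carbon migrates onto the carbenoid carbon with loss of chloride and retention at C3, giving 17; alkaline peroxide then replaces boron by hydroxyl at the new primary carbon C2 and does not epoxidise the unactivated prenyl alkene.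

Step 11
Reactants: 18 (2R)-2-[2-methoxy-4-(methoxymethoxy)phenyl]-3-[2-methoxy-4,6-bis(methoxymethoxy)-3-(3-methylbut-2-enyl)phenyl]propan-1-ol
Product: 19 4-[(2R)-3-hydroxy-2-(4-hydroxy-2-methoxyphenyl)propyl]-5-methoxy-6-(3-methylbut-2-enyl)benzene-1,3-diol
Conditions: HCl (aq, 3 M), MeOH, rt to 40 °C
Reagents that add atoms: none
Why: Acid-catalysed acetal exchange with methanol removes the three aryl methoxymethyl ethers as dimethoxymethane; aryl acetals cleave under mild conditions at which a prenyl group next to a phenol normally survives, so the temperature is kept low and the reaction is stopped at full conversion.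

Step 12
Reactants: 19 4-[(2R)-3-hydroxy-2-(4-hydroxy-2-methoxyphenyl)propyl]-5-methoxy-6-(3-methylbut-2-enyl)benzene-1,3-diol
Product: 20 (3R)-3-(4-hydroxy-2-methoxyphenyl)-5-methoxy-6-(3-methylbut-2-enyl)-3,4-dihydro-2H-chromen-7-ol
Conditions: PPh3, DIAD (slow addition), THF (0.005 M), 0 °C to rt
Reagents that add atoms: none
Why: Intramolecular Mitsunobu etherification: the primary alcohol is activated as its alkoxyphosphonium ion and displaced by the C8a hydroxyl in a 6-exo-tet closure; the C7 and C4' hydroxyls cannot reach C2 within the molecule, and dilution with slow addition disfavours their intermolecular reaction; C3 is not involved and keeps its configuration.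

## Compound list

1 | 2-methylbut-3-en-2-ol | C=CC(C)(C)O | starting material
2 | methyl 2-methylbut-3-en-2-yl carbonate | C=CC(C)(C)OC(=O)OC | intermediate
3 | 2,4,6-trihydroxybenzaldehyde | O=Cc1c(O)cc(O)cc1O | starting material
4 | 2-hydroxy-4,6-bis(methoxymethoxy)benzaldehyde | O=Cc1c(O)cc(OCOC)cc1OCOC | intermediate
5 | 2,4-bis(methoxymethoxy)-6-[(2-methylbut-3-en-2-yl)oxy]benzaldehyde | O=Cc1c(OC(C)(C)C=C)cc(OCOC)cc1OCOC | intermediate
6 | 2,4-bis(methoxymethoxy)-6-[(2-methylbut-3-en-2-yl)oxy]phenyl formate | O=COc1c(OC(C)(C)C=C)cc(OCOC)cc1OCOC | intermediate (not isolated)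
7 | 2,4-bis(methoxymethoxy)-6-[(2-methylbut-3-en-2-yl)oxy]phenol | Oc1c(OC(C)(C)C=C)cc(OCOC)cc1OCOC | intermediate
8 | 2,4-bis(methoxymethoxy)-6-[(2-methylbut-3-en-2-yl)oxy]phenyl trifluoromethanesulfonate | C=CC(C)(C)Oc1cc(OCOC)cc(OCOC)c1OS(=O)(=O)C(F)(F)F | intermediate
9 | 2-hydroxy-4,6-bis(methoxymethoxy)-3-(3-methylbut-2-enyl)phenyl trifluoromethanesulfonate | Oc1c(CC=C(C)C)c(OCOC)cc(OCOC)c1OS(=O)(=O)C(F)(F)F | intermediate
10 | 2-methoxy-4,6-bis(methoxymethoxy)-3-(3-methylbut-2-enyl)phenyl trifluoromethanesulfonate | COCOc1cc(OCOC)c(CC=C(C)C)c(OC)c1OS(=O)(=O)C(F)(F)F | intermediate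
11 | 4-bromo-3-methoxyphenol | COc1cc(O)ccc1Br | starting material
12 | 1-bromo-2-methoxy-4-(methoxymethoxy)benzene | COCOc1ccc(Br)c(OC)c1 | intermediate
13 | 4,4,5,5-tetramethyl-2-vinyl-1,3,2-dioxaborolane | C=CB1OC(C)(C)C(C)(C)O1 | starting material
14 | [2-methoxy-4-(methoxymethoxy)phenyl]lithium | [Li]c1ccc(OCOC)cc1OC | intermediate (not isolated)
15 | lithium 2-ethenyl-2-[2-methoxy-4-(methoxymethoxy)phenyl]-4,4,5,5-tetramethyl-1,3,2-dioxaborolan-2-uide | [Li+].C=C[B-]1(c2ccc(OCOC)cc2OC)OC(C)(C)C(C)(C)O1 | intermediate (not isolated)
16 | 2-{(1R)-1-[2-methoxy-4-(methoxymethoxy)phenyl]-2-[2-methoxy-4,6-bis(methoxymethoxy)-3-(3-methylbut-2-enyl)phenyl]ethyl}-4,4,5,5-tetramethyl-1,3,2-dioxaborolane | COc1cc(OCOC)ccc1[C@@H](Cc1c(OC)c(CC=C(C)C)c(OCOC)cc1OCOC)B1OC(C)(C)C(C)(C)O1 | intermediate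
17 | 2-{(2R)-2-[2-methoxy-4-(methoxymethoxy)phenyl]-3-[2-methoxy-4,6-bis(methoxymethoxy)-3-(3-methylbut-2-enyl)phenyl]propyl}-4,4,5,5-tetramethyl-1,3,2-dioxaborolane | COc1cc(OCOC)ccc1[C@@H](Cc1c(OC)c(CC=C(C)C)c(OCOC)cc1OCOC)CB1OC(C)(C)C(C)(C)O1 | intermediate (not isolated)
18 | (2R)-2-[2-methoxy-4-(methoxymethoxy)phenyl]-3-[2-methoxy-4,6-bis(methoxymethoxy)-3-(3-methylbut-2-enyl)phenyl]propan-1-ol | COc1cc(OCOC)ccc1[C@@H](Cc1c(OC)c(CC=C(C)C)c(OCOC)cc1OCOC)CO | intermediate
19 | 4-[(2R)-3-hydroxy-2-(4-hydroxy-2-methoxyphenyl)propyl]-5-methoxy-6-(3-methylbut-2-enyl)benzene-1,3-diol | COc1cc(O)ccc1[C@@H](Cc1c(OC)c(CC=C(C)C)c(O)cc1O)CO | intermediate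
20 | (3R)-3-(4-hydroxy-2-methoxyphenyl)-5-methoxy-6-(3-methylbut-2-enyl)-3,4-dihydro-2H-chromen-7-ol | COc1cc(O)ccc1[C@@H]1COc2cc(O)c(CC=C(C)C)c(OC)c2C1 | target

## Step count and least certain steps

Total: 12 steps. Longest linear sequence: 10 steps (steps 2–7 and 9–12, from 3). Steps 1 and 8 are side branches.

**Step 9 (key step).** Oxidative addition may be slow at a triflate that is electron-rich and flanked by a methoxyl and an acetal oxygen. Direct transfer of aryl or vinyl from boron to palladium may then outrun the metallate shift. The two ortho substituents may also disturb the fit in the chiral pocket and lower the facial selectivity.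

Fallback (from 12, back at 19): the two tasks of the chiral catalyst are separated.
- Bromine–lithium exchange on 12 and quenching with 2-isopropoxy-4,4,5,5-tetramethyl-1,3,2-dioxaborolane should give 2-[2-methoxy-4-(methoxymethoxy)phenyl]-4,4,5,5-tetramethyl-1,3,2-dioxaborolane F1.
- Suzuki–Miyaura coupling with 2-bromoprop-2-en-1-ol (PdCl2(dppf), K2CO3, dioxane/H2O) should give 2-[2-methoxy-4-(methoxymethoxy)phenyl]prop-2-en-1-ol F2.
- MOMCl and i-Pr2NEt should give 2-methoxy-4-(methoxymethoxy)-1-[3-(methoxymethoxy)prop-1-en-2-yl]benzene F3.
- Cobalt-catalysed enantioselective anti-Markovnikov hydroboration of this 1,1-disubstituted aryl alkene (chiral iminopyridine–oxazoline CoCl2 complex, NaBHEt3, HBpin) sets C3 and should give 2-{(2R)-2-[2-methoxy-4-(methoxymethoxy)phenyl]-3-(methoxymethoxy)propyl}-4,4,5,5-tetramethyl-1,3,2-dioxaborolane F4.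
- B-alkyl Suzuki–Miyaura coupling of this boronate with 10 joins C4 to C4a (Pd(OAc)2, RuPhos, K3PO4, toluene/H2O, 90 °C; a ligand class made for di-ortho-substituted aryl electrophiles). It should give (2R)-1-[2-methoxy-4,6-bis(methoxymethoxy)-3-(3-methylbut-2-enyl)phenyl]-2-[2-methoxy-4-(methoxymethoxy)phenyl]-3-(methoxymethoxy)propane F5.
- The conditions of step 11 remove all four acetals and return the route at 19.

**Step 11.** Protonation of the prenyl alkene may lead to ring closure by the freed C7 hydroxyl or to addition of methanol before all three acetals are gone.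

Fallback (from 18, back at 19): the protic acid is replaced by aprotic silyl exchange. TMSOTf and 2,2'-bipyridyl in MeCN at 0 °C convert the aryl acetals into silyl ethers and silylate the alcohol, which should give (2R)-2-[2-methoxy-4-(trimethylsilyloxy)phenyl]-3-[2-methoxy-3-(3-methylbut-2-enyl)-4,6-bis(trimethylsilyloxy)phenyl]-1-(trimethylsilyloxy)propane F7. Brief methanolysis (K2CO3 cat., MeOH) then gives 19.

**Step 12.** The C7 or C4' hydroxyl of one molecule may be alkylated by another, the azodicarboxylate may attack the very electron-rich ring A, or ring B may take part as a neighbouring group at the activated carbon.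

Fallback (from 18, back at 20): activation is separated from closure and no azo reagent meets the free polyphenol.
- Chlorination of 18 (PPh3, N-chlorosuccinimide, CH2Cl2) should give 1-[(2R)-3-chloro-2-[2-methoxy-4-(methoxymethoxy)phenyl]propyl]-2-methoxy-4,6-bis(methoxymethoxy)-3-(3-methylbut-2-enyl)benzene F8.
- The conditions of step 11 should give 4-[(2R)-3-chloro-2-(4-hydroxy-2-methoxyphenyl)propyl]-5-methoxy-6-(3-methylbut-2-enyl)benzene-1,3-diol F9; a primary chloride is inert to methanolic acid.
- Slow addition of this chloride to K2CO3 in degassed MeCN at 50 °C closes ring C by 6-exo-tet Williamson etherification to give 20.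

**Step 10.** The short-lived carbenoid may decompose before it adds to the hindered secondary benzylic boron, leaving the conversion incomplete. The benzylic boronate may also be protodeboronated by base.

Fallback (from 16, back at 17): the more persistent dichloromethyl carbenoid is used. LiCHCl2 (CH2Cl2, n-BuLi, THF, −100 °C), then ZnCl2 and warming, should give 2-{(2R)-1-chloro-2-[2-methoxy-4-(methoxymethoxy)phenyl]-3-[2-methoxy-4,6-bis(methoxymethoxy)-3-(3-methylbut-2-enyl)phenyl]propyl}-4,4,5,5-tetramethyl-1,3,2-dioxaborolane F6 as a mixture of epimers at the chlorine-bearing carbon. LiBHEt3 then adds hydride to boron, and a 1,2-hydride shift expels chloride to give 17, which is oxidised as in step 10.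

## Further compounds

F1 | step 9 | 2-[2-methoxy-4-(methoxymethoxy)phenyl]-4,4,5,5-tetramethyl-1,3,2-dioxaborolane | COCOc1ccc(B2OC(C)(C)C(C)(C)O2)c(OC)c1
F2 | step 9 | 2-[2-methoxy-4-(methoxymethoxy)phenyl]prop-2-en-1-ol | C=C(CO)c1ccc(OCOC)cc1OC
F3 | step 9 | 2-methoxy-4-(methoxymethoxy)-1-[3-(methoxymethoxy)prop-1-en-2-yl]benzene | C=C(COCOC)c1ccc(OCOC)cc1OC
F4 | step 9 | 2-{(2R)-2-[2-methoxy-4-(methoxymethoxy)phenyl]-3-(methoxymethoxy)propyl}-4,4,5,5-tetramethyl-1,3,2-dioxaborolane | COc1cc(OCOC)ccc1[C@@H](CB1OC(C)(C)C(C)(C)O1)COCOC
F5 | step 9 | (2R)-1-[2-methoxy-4,6-bis(methoxymethoxy)-3-(3-methylbut-2-enyl)phenyl]-2-[2-methoxy-4-(methoxymethoxy)phenyl]-3-(methoxymethoxy)propane | COc1cc(OCOC)ccc1[C@@H](Cc1c(OC)c(CC=C(C)C)c(OCOC)cc1OCOC)COCOC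
F6 | step 10 | 2-{(2R)-1-chloro-2-[2-methoxy-4-(methoxymethoxy)phenyl]-3-[2-methoxy-4,6-bis(methoxymethoxy)-3-(3-methylbut-2-enyl)phenyl]propyl}-4,4,5,5-tetramethyl-1,3,2-dioxaborolane (epimers at C1) | COc1cc(OCOC)ccc1[C@@H](Cc1c(OC)c(CC=C(C)C)c(OCOC)cc1OCOC)C(Cl)B1OC(C)(C)C(C)(C)O1
F7 | step 11 | (2R)-2-[2-methoxy-4-(trimethylsilyloxy)phenyl]-3-[2-methoxy-3-(3-methylbut-2-enyl)-4,6-bis(trimethylsilyloxy)phenyl]-1-(trimethylsilyloxy)propane | COc1cc(O[Si](C)(C)C)ccc1[C@@H](Cc1c(OC)c(CC=C(C)C)c(O[Si](C)(C)C)cc1O[Si](C)(C)C)CO[Si](C)(C)C
F8 | step 12 | 1-[(2R)-3-chloro-2-[2-methoxy-4-(methoxymethoxy)phenyl]propyl]-2-methoxy-4,6-bis(methoxymethoxy)-3-(3-methylbut-2-enyl)benzene | COc1cc(OCOC)ccc1[C@@H](Cc1c(OC)c(CC=C(C)C)c(OCOC)cc1OCOC)CCl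
F9 | step 12 | 4-[(2R)-3-chloro-2-(4-hydroxy-2-methoxyphenyl)propyl]-5-methoxy-6-(3-methylbut-2-enyl)benzene-1,3-diol | COc1cc(O)ccc1[C@@H](Cc1c(OC)c(CC=C(C)C)c(O)cc1O)CCl
A1 | alternative 1 | (3R)-5-methoxy-3-[2-methoxy-4-(triisopropylsilyloxy)phenyl]-6-(3-methylbut-2-enyl)chroman-7-ol | COc1cc(O[Si](C(C)C)(C(C)C)C(C)C)ccc1[C@@H]1COc2cc(O)c(CC=C(C)C)c(OC)c2C1
A2 | alternative 1 | (4R)-4-[2-methoxy-4-(triisopropylsilyloxy)phenyl]-2-oxabicyclo[4.2.0]oct-1(6)-en-7-one | O=C1CC2=C1C[C@H](c1ccc(O[Si](C(C)C)(C(C)C)C(C)C)cc1OC)CO2
A3 | alternative 1 | 1-methoxy-5-methylhex-4-en-1-yne | COC#CCC=C(C)C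
A4 | alternative 2 | (3R)-5-methoxy-3-[2-methoxy-4-(methoxymethoxy)phenyl]-7-(methoxymethoxy)-6-(3-methylbut-2-enyl)chroman | COc1cc(OCOC)ccc1[C@@H]1COc2cc(OCOC)c(CC=C(C)C)c(OC)c2C1
A5 | alternative 2 | 3-methoxy-2-{2-[2-methoxy-4-(methoxymethoxy)phenyl]prop-2-enyl}-5-(methoxymethoxy)-4-(3-methylbut-2-enyl)phenol | C=C(Cc1c(O)cc(OCOC)c(CC=C(C)C)c1OC)c1ccc(OCOC)cc1OC
A6 | alternative 3 | (3R)-5-methoxy-3-[2-methoxy-4-(methoxymethoxy)phenyl]-7-(methoxymethoxy)-6-(3-methylbut-2-enyl)-3,4-dihydrochromen-2-one | COc1cc(OCOC)ccc1[C@@H]1C(=O)Oc2cc(OCOC)c(CC=C(C)C)c(OC)c2C1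
A7 | alternative 3 | 3-methoxy-5-(methoxymethoxy)-4-(3-methylbut-2-enyl)-2-[(4-methylbenzenesulfonyl)methyl]phenol | Cc1ccc(cc1)S(=O)(=O)Cc1c(O)cc(OCOC)c(CC=C(C)C)c1OC
A8 | alternative 3 | pentafluorophenyl 2-[2-methoxy-4-(methoxymethoxy)phenyl]acetate | COCOc1ccc(CC(=O)Oc2c(F)c(F)c(F)c(F)c2F)c(OC)c1
A9 | alternative 3 | 3-methoxy-5-(methoxymethoxy)-4-(3-methylbut-2-enyl)-6-methylidenecyclohexa-2,4-dien-1-one | C=C1C(=O)C=C(OCOC)C(CC=C(C)C)=C1OC
A10 | alternative 3 | 2-{(2R)-3-hydroxy-2-[2-methoxy-4-(methoxymethoxy)phenyl]propyl}-3-methoxy-5-(methoxymethoxy)-4-(3-methylbut-2-enyl)phenol | COc1cc(OCOC)ccc1[C@@H](Cc1c(OC)c(CC=C(C)C)c(OCOC)cc1O)CO
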